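- If the east run turns its charge quickly, its yield at the asked time is a survival question: what share of the target made is still there?

| setting | west | north-east | south-east | south | east |
|---|---|---|---|---|---|
| starting material | 0.120 M | 0.120 M | 0.240 M | 0.120 M | 0.0400 M |
| reagent | 0.360 M | 0.360 M | 0.360 M | 0.720 M | 0.720 M |
| target |  | 0.0360 M |  |  |  |
| time |  |  |  |  | 26 min |

| run | time / min | [target] / M |
|---|---|---|
| west run | 3.2 | 0.0267 |
| west run | 6.5 | 0.0449 |
| west run | 9.8 | 0.0590 |
| west run | 13 | 0.0692 |
| west run | 16 | 0.0728 |
| west run | 20 | 0.0817 |
| west run | 23 | 0.0841 |
| west run | 26 | 0.0836 |
| north-east run | 3.2 | 0.0619 |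
| north-east run | 6.5 | 0.0788 |
| north-east run | 9.8 | 0.0920 |
| north-east run | 13 | 0.1013 |
| north-east run | 16 | 0.1072 |
| north-east run | 20 | 0.1121 |
| north-east run | 23 | 0.1133 |
| north-east run | 26 | 0.1142 |
| south-east run | 3.2 | 0.0404 |
| south-east run | 6.5 | 0.0681 |
| south-east run | 9.8 | 0.0917 |
| south-east run | 13 | 0.1073 |
| south-east run | 16 | 0.1191 |
| south-east run | 20 | 0.1286 |
| south-east run | 23 | 0.1363 |
| south-east run | 26 | 0.1409 |
| south run | 3.2 | 0.0615 |
| south run | 6.5 | 0.0880 |
| south run | 9.8 | 0.1023 |
| south run | 13 | 0.1040 |
| south run | 16 | 0.1043 |
| south run | 20 | 0.1056 |
| south run | 23 | 0.1026 |
| south run | 26 | 0.0985 |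

(readings scatter by 0.001 M)

* reaction order in [starting material] at the outset, round the charge of the west run, defined at two percent of the starting material turned into target (one fixed amount of target, the same in the runs compared)
* reaction order in [reagent] at the outset, round the charge of the west run, defined at two percent of the starting material turned into target
* target in the east run at 26 min, as a share of the starting material charged

- Overall: starting material + reagent -> target.
- Constant volume, constant temperature.
- What is held in complexes is read along with the free species.
- An order is taken over about fifteen percent of the charge, up and down.

- Read the loss from the south run, whose readings fall late: between 20 min and 26 min the target goes from 88.0% to 82.1% of the charge, a loss reading of 0.0116 min⁻¹.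
- Set the bound from above: the yield in the east run cannot pass the whole charge.
- Set the bound from below, for a charge that does turn in full: let it all turn at the start, so that each target molecule is exposed for the full 26 min; the share kept at this loss reading is 74.0%.
- Tighten the lower bound with the making time. Treat making at the reagent charge of the south run as pseudo-first-order: 51.3% of the charge is turned by 3.2 min, which gives 0.225 min⁻¹ and a mean delay of 4.45 min.
- Note that east may turn faster still: at one reagent charge, the west run turned 22.3% by 3.2 min and the larger south-east charge 16.8%.
- Commit to the survival share, the loss factor over the time left after the mean delay: 77.9%.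
- Place the forecast: it gives 0.6 (0.35 to 0.85) and 1.4 (1.1 to 1.8) for the orders, and 78% (66% to 88%) for the yield. Its yield stands inside the bracket, but its low end falls below my lower bound. Its grounds differ from mine: “East should convert quickly to about 90%, then lose about 14% by 26 min, leaving roughly 78%.”
- Read the result: the orders are 0.75 and 1.7, and the east run gives 82.3%.

    starting material + 2 reagent → target + reagent (1.716 M⁻² min⁻¹)
    target → decomposed product (0.008760 min⁻¹)
    starting material + reagent ⇌ idle substrate-reagent adduct, settled at all times (3.110 M⁻¹)

- Hold the survival share of 77.9% against the east run: the flask stands 4.4 percentage points higher. The east run falls short of its whole charge through the reaction of target to decomposed product: with that step removed, the east run gives 99.9% instead of 82.3%, and the step accounts for 99% of what is missing. The south run, whose readings supplied the survival share, reads 82.1% of its charge at 26 min, 4.2 points above that share.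

(The runs come from a simulation with constants of no real substance.)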